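The ratio of second end groups charged to first end groups charged, 90.0% in the flask, is the ceiling on conversion: each turnover into links or rings takes one group of each kind, and the flask holds fewer second end groups than first end groups, which makes the second end groups the limiting reagent.

| flask | first end groups | second end groups | remark | time |
|---|---|---|---|---|
| east | 0.80 M | 0.48 M | run made earlier |  |
| north | 0.80 M | 1.1 M | run made earlier |  |
| flask | 0.80 M | 0.720 M |  | 15 d |

- east (time / d: first end groups / %, links / %, rings / %): 1.25: 37, 24, 36; 4.00: 41, 27, 33; 6.00: 38, 25, 33; 10.0: 40, 23, 35; 15.0: 38, 27, 36; 20.0: 42, 25, 34
- north (time / d: first end groups / %, links / %, rings / %): 3.00: 3, 68, 27; 6.00: 0, 72, 30; 10.0: 0, 69, 31; 12.0: 0, 69, 30; 15.0: 0, 68, 28; 20.0: 0, 70, 28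

(readings scatter by 1.5 percentage points)

- what is said of links includes crystals
- crystals is a solid; its amount is given per volume of the solution
- steps thought possible: first end groups + second end groups -> rings; first end groups + second end groups -> links; crystals <-> links
- the reaction counts as stopped when no species that holds the first end groups changes by six tenths of a point or more over the second half of the time

1. why nothing more happens at 15 d, or that something still does (all of the first end groups has reacted / it is still moving / forward and back rates have come level / the second end groups has run out first)
2. part of the first end groups gone at 15 d
3. the links standing at 15 d, as a percentage of the first end groups charged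
4. the rings standing at 15 d, as a percentage of the first end groups charged

The east run looks nearly like the flask, with the same charge of first end groups, but its ceiling is 60.0%. Its first end groups read 37% at 1.25 d and 42% at 20.0 d, around the 40.0% that this ceiling leaves, so the east run reads as stopped at its ceiling. The north run holds more second end groups than first end groups, a ratio of 1.38, and its first end groups read 0% at 6.00 d.

The flask stands 12.0 times as long as the east run took to its first reading. The reckoning here therefore puts the flask at its ceiling by the asked time, with 10.0% of the first end groups left over.

The forecast reads: the second end groups has run out first, with 90% of the first end groups gone. Holding that “Selectivity shifts towards links” as second end groups rise, it expects 46% links and 44% rings.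

The flask gives: the second end groups has run out first, with 90.0% gone, 45.8% links and 44.2% rings.

    first end groups + second end groups → rings, rate k1*[first end groups] as long as [second end groups] is above zero (k = 1.10 × 10⁻⁴ /s)
    first end groups + second end groups → links (k = 3.99 × 10⁻⁴ /M/s)
    crystals ⇌ links, rate k3*(cs3 - [links]) while solid is left; crystals form when [links] > cs3 (solubility = 23.0 mM, k = 0.00115 /s)

The half-life of first end groups by the step into links, 1.1 h at 0.0142 d, is short against the 15 d of the flask, and the flask already stands at its ceiling of 90.0% by 1.50 d, with first end groups at 10.0% and second end groups at 0%. The neighbouring flask charged with 1.4 M of first end groups has a ceiling of 51.4% and shows a conversion of 51.4% at 15.0 d, its second end groups standing at 0%.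

The numbers in the tables come from a simulation with constants of no real substance, and the scatter is random.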